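The data were generated by integration from invented constants, noise included.

Start with the easy step: the winter run is the dawn charge left standing longer, so it needs no new chemistry, just dawn's readings carried from 12 min to 24 min. Here is my quick number for the winter run, reckoned from the dawn run's readings.

| flask | substrate | partner | product | time |
|---|---|---|---|---|
| dawn | 0.120 M | 0.180 M |  |  |
| dusk | 0.0600 M | 0.120 M |  |  |
| spring | 0.120 M | 0.360 M |  |  |
| midnight | 0.120 M | 0.180 M | 0.0360 M |  |
| winter | 0.120 M | 0.180 M |  | 24 min |

| run | time / min | [product] / M |
|---|---|---|
| dawn run | 1.5 | 0.0308 |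
| dawn run | 3.0 | 0.0514 |
| dawn run | 4.5 | 0.0672 |
| dawn run | 6.0 | 0.0766 |
| dawn run | 7.5 | 0.0836 |
| dawn run | 9.0 | 0.0908 |
| dawn run | 10 | 0.0927 |
| dawn run | 12 | 0.0997 |
| dusk run | 1.5 | 0.0090 |
| dusk run | 3.0 | 0.0212 |
| dusk run | 4.5 | 0.0244 |
| dusk run | 6.0 | 0.0305 |
| dusk run | 7.5 | 0.0339 |
| dusk run | 9.0 | 0.0377 |
| dusk run | 10 | 0.0399 |
| dusk run | 12 | 0.0440 |
| spring run | 1.5 | 0.0588 |
| spring run | 3.0 | 0.0912 |
| spring run | 4.5 | 0.1078 |
| spring run | 6.0 | 0.1132 |
| spring run | 7.5 | 0.1154 |
| spring run | 9.0 | 0.1186 |
| spring run | 10 | 0.1190 |
| spring run | 12 | 0.1199 |
| midnight run | 1.5 | 0.0787 |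
| midnight run | 3.0 | 0.1014 |
| midnight run | 4.5 | 0.1132 |
| midnight run | 6.0 | 0.1247 |
| midnight run | 7.5 | 0.1318 |
| midnight run | 9.0 | 0.1357 |
| midnight run | 10 | 0.1409 |
| midnight run | 12 | 0.1417 |

(each reading ± 0.001 M)

- Overall: substrate + partner -> product.
- Constant volume, constant temperature.
- The analysis sees a species whether free or bound.
- An order is taken over about fifteen percent of the charge, up and down.

1. how the opening rate goes with [substrate] round the charge of the dawn run: the exponent of the rate at two percent of substrate gone to product (one fixed amount of product, the same in the runs compared)
2. how the opening rate goes with [partner] round the charge of the dawn run: the exponent of the rate at two percent of substrate gone to product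
3. the dusk run starts with 0.0600 M less of substrate and of partner than the dawn run, and with no product. Compared where both hold the same amount of substrate, once fifteen percent of what the dusk run was charged with has turned into product, is the dusk run faster, slower or alike (within a tenth)?
4. product in the winter run at 24 min, as a share of the substrate charged

Substrate is the limiting reagent, with 0.120 M against 0.180 M of partner, and each product takes one of each. So freeze a single number, k, the rate divided by [substrate][partner], taken as steady from the start of the dawn run to its last reading. Then:

ln( ([partner]/[substrate]) / (partner charged/substrate charged) ) = k × (partner charged − substrate charged) × t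

Dawn's 0.0997 M at 12 min gives k = 1.35 /M/min. Running the same line to 24 min:

product in winter = 94.7% of the substrate charged

That leaves 5.30% of the substrate charged unmade, so my number for winter is 94.7%.

The first readings give the orders. The spring run has twice dawn's partner and shows 1.91 times dawn's product at 1.5 min. Dawn over dusk shows 3.42 where the charges multiply to 3.00. I take 1 for each.

But k is not quite frozen. The dusk run's last reading gives 1.20 /M/min, below dawn's. The midnight run, charged with product, made 0.0427 M by 1.5 min against dawn's 0.0308 M. Where dusk and dawn hold equal substrate, the dawn run holds 0.0600 M more product than the dusk run, so I call the dusk run slower.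

The forecast reads 1 and 1 for the orders, slower for dusk and 95.5% for winter, on this ground: “This points to mild autocatalysis”.

The simulation gives 1.0 and 1.0, slower, and 93.9% for winter at 24 min, which is 0.80 percentage points below my figure.

    substrate + partner → product + by-product (1.062 /M/min)
    substrate + partner + product → 2 product (14.22 /M²/min)
    partner + by-product ⇌ reagent-by-product salt, settled at all times (41.00 /M)

The power-law fit over all runs forecasts 95.0% for the winter run. Put on the spring run, k = 1.35 /M/min has half of the substrate made at 1.58 min, and the spring run reaches that mark at 1.52 min.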